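## Retrosynthetic overview

1. Last bond: the C(sp3)–C(sp2) bond between the ethylene linker and the cyclohexene, made by B-alkyl Suzuki coupling of a vinyl-bearing bicycle with a tetrasubstituted enol triflate; then global desilylation.
2. Right half: the cyclohexene ring is bought as 2-methylcyclohexane-1,3-dione; C-allylation, CBS desymmetrisation (both stereocentres), α-methylation and enol triflate, cross-metathesis for the side chain.
3. Left half: (3S,6E)-nerolidol supplies the tertiary carbinol; Shi bis-epoxidation, cross-metathesis to an allylsilane, then one epoxide-opening cascade.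
4. Ring order: in the cascade the oxepane ring closes first (internal epoxide oxygen onto the terminal epoxide), then the cyclohexane ring (allylsilane onto the epoxonium ion); the cyclohexene ring is only decorated.

Assumption: (3S,6E)-nerolidol (natural (+)-trans-nerolidol), allyltriethylsilane and the D-fructose-derived Shi ketone are bought; compound 7 is carried as a C6 epimer mixture (that centre is erased in step 5).

## Route

Step 1
Reactants: 1 2-methylcyclohexane-1,3-dione; 2 allyl bromide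
Product: 3 2-methyl-2-(prop-2-en-1-yl)cyclohexane-1,3-dione
Conditions: 1 M aq NaOH, 2 (1.3 equiv), rt, 16 h
Reagents that add atoms: none
Why: C-alkylation (SN2) of the stabilised 1,3-diketone enolate with the allylic bromide gives the 2,2-disubstituted dione, whose C2 is still prochiral.

Step 2
Reactants: 3 2-methyl-2-(prop-2-en-1-yl)cyclohexane-1,3-dione
Product: 4 (2R,3R)-3-hydroxy-2-methyl-2-(prop-2-en-1-yl)cyclohexan-1-one
Conditions: (S)-2-methyl-CBS-oxazaborolidine (0.2 equiv), catecholborane (1.2 equiv), toluene, −78 °C; then MeOH, aq NaHCO3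
Reagents that add atoms: none
Why: Corey–Bakshi–Shibata reduction desymmetrises the dione: with the quaternary carbon as the large group the (S)-catalyst gives the (3R) carbinol, and hydride enters from the methyl side (anti to allyl), so the quaternary centre (2R, OH cis to allyl) is fixed in the same event.

Step 3
Reactants: 4 (2R,3R)-3-hydroxy-2-methyl-2-(prop-2-en-1-yl)cyclohexan-1-one
Product: 5 (2R,3R)-2-methyl-2-(prop-2-en-1-yl)-3-(triethylsilyloxy)cyclohexan-1-one
Conditions: Et3SiCl, imidazole, DMF, 0 °C to rt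
Reagents that add atoms: chlorotriethylsilane, CC[Si](Cl)(CC)CC
Why: Silyl ether formation blocks retro-aldol cleavage of the β-hydroxy ketone under the strong bases that follow; no stereocentre is touched.

Step 4
Reactants: 5 (2R,3R)-2-methyl-2-(prop-2-en-1-yl)-3-(triethylsilyloxy)cyclohexan-1-one
Product: 7 (2R,3R)-2,6-dimethyl-2-(prop-2-en-1-yl)-3-(triethylsilyloxy)cyclohexan-1-one (C6 epimer mixture), via lithium enolate 6 (not isolated)
Conditions: LiN(iPr)2 (1.1 equiv), THF, −78 °C; then MeI, −78 to −20 °C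
Reagents that add atoms: iodomethane, CI
Why: Enolate alkylation is regiospecific because C2 is quaternary and only C6 carries α-hydrogens; the new C6 centre is uncontrolled and irrelevant.

Step 5
Reactants: 7 (2R,3R)-2,6-dimethyl-2-(prop-2-en-1-yl)-3-(triethylsilyloxy)cyclohexan-1-one
Product: 9 (5R,6R)-2,6-dimethyl-6-(prop-2-en-1-yl)-5-(triethylsilyloxy)cyclohex-1-en-1-yl trifluoromethanesulfonate, via potassium enolate 8 (not isolated)
Conditions: KN(SiMe3)2 (1.3 equiv), THF, −78 to 0 °C; then PhNTf2, −78 °C to rt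
Reagents that add atoms: N-phenylbis(trifluoromethanesulfonimide), O=S(=O)(N(c1ccccc1)S(=O)(=O)C(F)(F)F)C(F)(F)F
Why: Enol triflate formation by O-sulfonylation of the only possible enolate gives the tetrasubstituted ring alkene in its final position and removes the C6 stereocentre.

Step 6
Reactants: 9 (5R,6R)-2,6-dimethyl-6-(prop-2-en-1-yl)-5-(triethylsilyloxy)cyclohex-1-en-1-yl trifluoromethanesulfonate; 10 2-methylbut-3-en-2-ol
Product: 11 (5R,6R)-6-[(2E)-4-hydroxy-4-methylpent-2-en-1-yl]-2,6-dimethyl-5-(triethylsilyloxy)cyclohex-1-en-1-yl trifluoromethanesulfonate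
Conditions: 10 (5 equiv), second-generation Grubbs catalyst (5 mol %), CH2Cl2, 40 °C
Reagents that add atoms: none
Why: Olefin cross-metathesis between the terminal allyl group and the non-dimerising tertiary allylic alcohol gives the E alkene (bulky CMe2OH terminus), while the tetrasubstituted enol triflate is inert.

Step 7
Reactants: 12 (3S,6E)-3,7,11-trimethyldodeca-1,6,10-trien-3-ol ((3S,6E)-nerolidol)
Product: 13 triethyl{[(3S,6E)-3,7,11-trimethyldodeca-1,6,10-trien-3-yl]oxy}silane
Conditions: Et3SiOTf, 2,6-lutidine, CH2Cl2, −78 to 0 °C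
Reagents that add atoms: triethylsilyl trifluoromethanesulfonate, CC[Si](CC)(CC)OS(=O)(=O)C(F)(F)F
Why: Silylation of the tertiary alcohol with the silyl triflate stops the hydroxyl from opening the nearby epoxide later; the purchased (3S) centre becomes C7 of the bicycle.

Step 8
Reactants: 13 triethyl{[(3S,6E)-3,7,11-trimethyldodeca-1,6,10-trien-3-yl]oxy}silane
Product: 14 (3S,6R,7R,10R)-6,7:10,11-diepoxy-3,7,11-trimethyl-3-(triethylsilyloxy)dodec-1-ene
Conditions: D-fructose-derived Shi ketone (0.6 equiv), KHSO5 (as 2KHSO5·KHSO4·K2SO4), K2CO3, Bu4NHSO4, MeCN/CH2(OMe)2/aq Na2B4O7 buffer (pH 10.5), 0 °C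
Reagents that add atoms: potassium peroxymonosulfate, [K+].[O-]S(=O)(=O)OO
Why: Shi asymmetric epoxidation: the chiral dioxirane adds oxygen through a spiro transition state to the same face of both electron-rich trisubstituted alkenes, setting (6R,7R) and (10R) under catalyst control and leaving the hindered monosubstituted vinyl group alone.

Step 9
Reactants: 14 (3S,6R,7R,10R)-6,7:10,11-diepoxy-3,7,11-trimethyl-3-(triethylsilyloxy)dodec-1-ene; 15 allyltriethylsilane
Product: 16 (2E,4S,7R,8R,11R)-7,8:11,12-diepoxy-4,8,12-trimethyl-1-(triethylsilyl)-4-(triethylsilyloxy)tridec-2-ene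
Conditions: 15 (6 equiv), second-generation Hoveyda–Grubbs catalyst (10 mol %), CH2Cl2, 40 °C
Reagents that add atoms: none
Why: Olefin cross-metathesis of the only remaining alkene with excess allylsilane installs the cascade terminator; the fully substituted allylic carbon prevents homodimerisation of 14 and enforces E geometry.

Step 10
Reactants: 16 (2E,4S,7R,8R,11R)-7,8:11,12-diepoxy-4,8,12-trimethyl-1-(triethylsilyl)-4-(triethylsilyloxy)tridec-2-ene
Product: 17 (3R,5aR,6R,7S,9aR)-6-ethenyl-2,2,5a,7-tetramethyl-3,7-bis(triethylsilyloxy)decahydro-1-benzoxepine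
Conditions: Et3SiOTf (0.2 equiv), 2,6-di-tert-butyl-4-methylpyridine (0.5 equiv), CH2Cl2, −78 °C; then Et3N, aq NaHCO3
Reagents that add atoms: none
Why: Epoxide-opening cascade with intramolecular Sakurai termination: the silylated terminal epoxide is opened at its tertiary carbon by the internal epoxide oxygen (oxepane, C3 retained), the epoxonium ion is opened with inversion at its tertiary carbon by the allylsilane through a chair transition state with the new vinyl group equatorial (trans fusion, 6R), and loss of Et3Si+ returns the catalyst, so 17 is an isomer of 16.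

Step 11
Reactants: 17 (3R,5aR,6R,7S,9aR)-6-ethenyl-2,2,5a,7-tetramethyl-3,7-bis(triethylsilyloxy)decahydro-1-benzoxepine; 11 (5R,6R)-6-[(2E)-4-hydroxy-4-methylpent-2-en-1-yl]-2,6-dimethyl-5-(triethylsilyloxy)cyclohex-1-en-1-yl trifluoromethanesulfonate
Product: 19 (3E)-5-[(1S,6R)-1,3-dimethyl-2-{2-[(3R,5aR,6R,7S,9aR)-2,2,5a,7-tetramethyl-3,7-bis(triethylsilyloxy)decahydro-1-benzoxepin-6-yl]ethyl}-6-(triethylsilyloxy)cyclohex-2-en-1-yl]-2-methylpent-3-en-2-ol, via alkylborane 18 (not isolated)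
Conditions: 17, 9-BBN dimer, THF, rt to 40 °C; then degassed H2O, 11, PdCl2(dppf) (10 mol %), AsPh3, Cs2CO3, DMF, 50 °C
Reagents that add atoms: none
Why: Anti-Markovnikov hydroboration of the vinyl group followed by B-alkyl Suzuki–Miyaura coupling with the enol triflate forms the linker bond with the tetrasubstituted alkene already in place; no stereocentre is touched.

Step 12
Reactants: 19 (3E)-5-[(1S,6R)-1,3-dimethyl-2-{2-[(3R,5aR,6R,7S,9aR)-2,2,5a,7-tetramethyl-3,7-bis(triethylsilyloxy)decahydro-1-benzoxepin-6-yl]ethyl}-6-(triethylsilyloxy)cyclohex-2-en-1-yl]-2-methylpent-3-en-2-ol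
Product: 20 target
Conditions: HF·pyridine, excess pyridine, THF, 0 °C to rt
Reagents that add atoms: none
Why: Buffered fluoride desilylation removes all three triethylsilyl ethers without ionising the tertiary allylic alcohol; no stereocentre is affected.

## Compound list

1 | 2-methylcyclohexane-1,3-dione | CC1C(=O)CCCC1=O | starting material
2 | allyl bromide (3-bromoprop-1-ene) | C=CCBr | starting material
3 | 2-methyl-2-(prop-2-en-1-yl)cyclohexane-1,3-dione | C=CCC1(C)C(=O)CCCC1=O | intermediate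
4 | (2R,3R)-3-hydroxy-2-methyl-2-(prop-2-en-1-yl)cyclohexan-1-one | O=C1[C@](C)(CC=C)[C@H](O)CCC1 | intermediate
5 | (2R,3R)-2-methyl-2-(prop-2-en-1-yl)-3-(triethylsilyloxy)cyclohexan-1-one | O=C1[C@](C)(CC=C)[C@H](O[Si](CC)(CC)CC)CCC1 | intermediate
6 | lithium (5R,6R)-6-methyl-6-(prop-2-en-1-yl)-5-(triethylsilyloxy)cyclohex-1-en-1-olate | C1=C([O-])[C@](C)(CC=C)[C@H](O[Si](CC)(CC)CC)CC1.[Li+] | intermediate
7 | (2R,3R)-2,6-dimethyl-2-(prop-2-en-1-yl)-3-(triethylsilyloxy)cyclohexan-1-one (C6 epimer mixture) | O=C1[C@](C)(CC=C)[C@H](O[Si](CC)(CC)CC)CCC1C | intermediate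
8 | potassium (5R,6R)-2,6-dimethyl-6-(prop-2-en-1-yl)-5-(triethylsilyloxy)cyclohex-1-en-1-olate | CC1=C([O-])[C@](C)(CC=C)[C@H](O[Si](CC)(CC)CC)CC1.[K+] | intermediate
9 | (5R,6R)-2,6-dimethyl-6-(prop-2-en-1-yl)-5-(triethylsilyloxy)cyclohex-1-en-1-yl trifluoromethanesulfonate | CC1=C(OS(=O)(=O)C(F)(F)F)[C@](C)(CC=C)[C@H](O[Si](CC)(CC)CC)CC1 | intermediate
10 | 2-methylbut-3-en-2-ol | C=CC(C)(C)O | starting material
11 | (5R,6R)-6-[(2E)-4-hydroxy-4-methylpent-2-en-1-yl]-2,6-dimethyl-5-(triethylsilyloxy)cyclohex-1-en-1-yl trifluoromethanesulfonate | CC1=C(OS(=O)(=O)C(F)(F)F)[C@](C)(C/C=C/C(C)(C)O)[C@H](O[Si](CC)(CC)CC)CC1 | intermediate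
12 | (3S,6E)-3,7,11-trimethyldodeca-1,6,10-trien-3-ol ((3S,6E)-nerolidol) | C=C[C@@](C)(O)CC/C=C(\C)CCC=C(C)C | starting material
13 | triethyl{[(3S,6E)-3,7,11-trimethyldodeca-1,6,10-trien-3-yl]oxy}silane | C=C[C@@](C)(O[Si](CC)(CC)CC)CC/C=C(\C)CCC=C(C)C | intermediate
14 | (3S,6R,7R,10R)-6,7:10,11-diepoxy-3,7,11-trimethyl-3-(triethylsilyloxy)dodec-1-ene | C=C[C@@](C)(O[Si](CC)(CC)CC)CC[C@H]1O[C@]1(C)CC[C@H]2OC2(C)C | intermediate
15 | allyltriethylsilane (triethyl(prop-2-en-1-yl)silane) | C=CC[Si](CC)(CC)CC | starting material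
16 | (2E,4S,7R,8R,11R)-7,8:11,12-diepoxy-4,8,12-trimethyl-1-(triethylsilyl)-4-(triethylsilyloxy)tridec-2-ene | CC[Si](CC)(CC)C/C=C/[C@@](C)(O[Si](CC)(CC)CC)CC[C@H]1O[C@]1(C)CC[C@H]2OC2(C)C | intermediate
17 | (3R,5aR,6R,7S,9aR)-6-ethenyl-2,2,5a,7-tetramethyl-3,7-bis(triethylsilyloxy)decahydro-1-benzoxepine | C=C[C@@H]1[C@@]2(C)CC[C@@H](O[Si](CC)(CC)CC)C(C)(C)O[C@@H]2CC[C@]1(C)O[Si](CC)(CC)CC | intermediate
18 | 9-{2-[(3R,5aR,6R,7S,9aR)-2,2,5a,7-tetramethyl-3,7-bis(triethylsilyloxy)decahydro-1-benzoxepin-6-yl]ethyl}-9-borabicyclo[3.3.1]nonane | B1(C2CCCC1CCC2)CC[C@@H]3[C@@]4(C)CC[C@@H](O[Si](CC)(CC)CC)C(C)(C)O[C@@H]4CC[C@]3(C)O[Si](CC)(CC)CC | intermediate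
19 | (3E)-5-[(1S,6R)-1,3-dimethyl-2-{2-[(3R,5aR,6R,7S,9aR)-2,2,5a,7-tetramethyl-3,7-bis(triethylsilyloxy)decahydro-1-benzoxepin-6-yl]ethyl}-6-(triethylsilyloxy)cyclohex-2-en-1-yl]-2-methylpent-3-en-2-ol | CC1=C(CC[C@@H]2[C@@]3(C)CC[C@@H](O[Si](CC)(CC)CC)C(C)(C)O[C@@H]3CC[C@]2(C)O[Si](CC)(CC)CC)[C@](C)(C/C=C/C(C)(C)O)[C@H](O[Si](CC)(CC)CC)CC1 | intermediate
20 | (3R,5aR,6R,7S,9aR)-6-{2-[(5R,6S)-5-hydroxy-6-[(2E)-4-hydroxy-4-methylpent-2-en-1-yl]-2,6-dimethylcyclohex-1-en-1-yl]ethyl}-2,2,5a,7-tetramethyldecahydro-1-benzoxepine-3,7-diol | CC1=C(CC[C@@H]2[C@@]3(C)CC[C@@H](O)C(C)(C)O[C@@H]3CC[C@]2(C)O)[C@](C)(C/C=C/C(C)(C)O)[C@H](O)CC1 | target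

## Step count and risks

Total steps: 12. Longest linear sequence: 8 steps (steps 1–6, then 11 and 12, from 2-methylcyclohexane-1,3-dione); the nerolidol branch reaches 17 in 4 steps.

The three steps most likely to fail:

Step 9 (cross-metathesis on the silylated tertiary allylic ether). The vinyl group sits on a fully substituted carbon carrying a bulky silyloxy group and may not engage the catalyst. The fallback sets out from 12 and comes back to the route at 16. It changes the order of protection and C–C bond formation so that the metathesis runs on the free tertiary allylic alcohol, a much better partner. Unprotected 12 is epoxidised under the conditions of step 8 to the diepoxy alcohol (3S,6R,7R,10R)-6,7:10,11-diepoxy-3,7,11-trimethyldodec-1-en-3-ol F1, which is kept cold and slightly basic because its hydroxyl can open the nearer epoxide. F1 is cross-metathesised with 15 (second-generation Hoveyda–Grubbs catalyst, CH2Cl2, 40 °C) to the hydroxy allylsilane (2E,4S,7R,8R,11R)-7,8:11,12-diepoxy-4,8,12-trimethyl-1-(triethylsilyl)tridec-2-en-4-ol F2. Silylation of F2 (Et3SiOTf, 2,6-lutidine, CH2Cl2, −78 °C) gives 16.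

Step 10 (cascade). The tertiary allylic silyl ether next to the allylsilane can ionise and lose both groups to a diene, and the ring-junction-adjacent carbon C6 is set only under kinetic control. The fallback sets out from 14 and comes back to the route at 17. It replaces the allylsilane by a silyl enol ether, so no allylic ether is present and C6 becomes an epimerisable aldehyde carbon set by equilibration. Hydroboration–oxidation of the vinyl group of 14 (9-BBN, THF; then NaBO3·4H2O) gives the primary alcohol (3S,6R,7R,10R)-6,7:10,11-diepoxy-3,7,11-trimethyl-3-(triethylsilyloxy)dodecan-1-ol F3. Dess–Martin oxidation (NaHCO3 buffer) gives the aldehyde (3S,6R,7R,10R)-6,7:10,11-diepoxy-3,7,11-trimethyl-3-(triethylsilyloxy)dodecanal F4. Enolisation and O-silylation (KN(SiMe3)2, Et3SiCl, THF, −78 °C) gives the enol ether (3S,6R,7R,10R)-6,7:10,11-diepoxy-3,7,11-trimethyl-1,3-bis(triethylsilyloxy)dodec-1-ene F5 as an E/Z mixture. The same Et3SiOTf-catalysed cascade, now ended by the enol ether β-carbon, gives the bicyclic aldehyde (3R,5aR,6R,7S,9aR)-2,2,5a,7-tetramethyl-3,7-bis(triethylsilyloxy)decahydro-1-benzoxepine-6-carbaldehyde F6, whose formyl group is brought equatorial with Et3N if needed. Wittig methylenation (Ph3P=CH2, THF, −78 to 0 °C) then gives 17.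

Step 11 (B-alkyl Suzuki coupling at a tetrasubstituted enol triflate flanked by a quaternary carbon). Oxidative addition and transmetalation from boron may both be too slow, leaving triflate hydrolysis and protodeboronation. The fallback sets out from 17 and comes back to the route at 19. It abandons the organoboron route for a cross-electrophile coupling in which the alkyl partner reaches nickel as a radical, which is less sensitive to crowding. The borane from 17 and 9-BBN is cleaved with I2/NaOMe (MeOH, 0 °C) to the primary iodide (3R,5aR,6R,7S,9aR)-6-(2-iodoethyl)-2,2,5a,7-tetramethyl-3,7-bis(triethylsilyloxy)decahydro-1-benzoxepine F7. F7 and 11 are then joined by nickel-catalysed reductive coupling (NiBr2(MeOCH2CH2OMe), 4,4'-di-tert-butyl-2,2'-bipyridine, Zn dust, N,N-dimethylacetamide, rt) to give 19.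

## Further compounds

F1 | step 9 | (3S,6R,7R,10R)-6,7:10,11-diepoxy-3,7,11-trimethyldodec-1-en-3-ol | C=C[C@@](C)(O)CC[C@H]1O[C@]1(C)CC[C@H]2OC2(C)C
F2 | step 9 | (2E,4S,7R,8R,11R)-7,8:11,12-diepoxy-4,8,12-trimethyl-1-(triethylsilyl)tridec-2-en-4-ol | CC[Si](CC)(CC)C/C=C/[C@@](C)(O)CC[C@H]1O[C@]1(C)CC[C@H]2OC2(C)C
F3 | step 10 | (3S,6R,7R,10R)-6,7:10,11-diepoxy-3,7,11-trimethyl-3-(triethylsilyloxy)dodecan-1-ol | OCC[C@@](C)(O[Si](CC)(CC)CC)CC[C@H]1O[C@]1(C)CC[C@H]2OC2(C)C
F4 | step 10 | (3S,6R,7R,10R)-6,7:10,11-diepoxy-3,7,11-trimethyl-3-(triethylsilyloxy)dodecanal | O=CC[C@@](C)(O[Si](CC)(CC)CC)CC[C@H]1O[C@]1(C)CC[C@H]2OC2(C)C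
F5 | step 10 | (3S,6R,7R,10R)-6,7:10,11-diepoxy-3,7,11-trimethyl-1,3-bis(triethylsilyloxy)dodec-1-ene (E/Z mixture) | CC[Si](CC)(CC)OC=C[C@@](C)(O[Si](CC)(CC)CC)CC[C@H]1O[C@]1(C)CC[C@H]2OC2(C)C
F6 | step 10 | (3R,5aR,6R,7S,9aR)-2,2,5a,7-tetramethyl-3,7-bis(triethylsilyloxy)decahydro-1-benzoxepine-6-carbaldehyde | O=C[C@@H]1[C@@]2(C)CC[C@@H](O[Si](CC)(CC)CC)C(C)(C)O[C@@H]2CC[C@]1(C)O[Si](CC)(CC)CC
F7 | step 11 | (3R,5aR,6R,7S,9aR)-6-(2-iodoethyl)-2,2,5a,7-tetramethyl-3,7-bis(triethylsilyloxy)decahydro-1-benzoxepine | ICC[C@@H]1[C@@]2(C)CC[C@@H](O[Si](CC)(CC)CC)C(C)(C)O[C@@H]2CC[C@]1(C)O[Si](CC)(CC)CC
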